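**Retrosynthetic overview**
1. The target is cut last at the diene C–C bond between C(CH3)= and the CH=CH attached to ring A: a ring-A (E)-alkenyl iodide plus a ring-B (Z)-alkenylsilane (Hiyama–Denmark coupling). No side-chain olefin therefore has to face singlet oxygen.
2. Ring B is a 7-oxabicyclo[4.1.0]hept-3-ene whose hydroxyls at C2 and C5 are cis to each other and anti to the C1–C6 oxirane, with the olefin C3=C4 between them. This is the pattern of a benzene oxide whose diene C2–C5 has been capped by O2, so the oxirane bond C1–C6 is closed by oxepin → arene oxide 6π electrocyclisation and trapped with singlet oxygen.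
3. The 2,5-disubstituted oxepin comes from a cyclohexa-1,4-diene (Diels–Alder of a 2-(silyloxymethyl)butadiene with methyl propiolate) by directed epoxidation, bromination and double dehydrobromination. Its only stereocentre, the (S)-carbinol beside the ring (CBS reduction), relays chirality to all four ring centres.
4. Ring A comes from geranyl acetate by Shi epoxidation and cationic epoxy-olefin cyclisation, then Takai olefination.
5. Ring order: ring-A carbocycle and the cyclohexadiene (separately), then the oxepin, then oxirane and cyclohexene of ring B together in the key step.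

Key step: step 9

Remark on the chemistry: the oxepin is drawn as such but equilibrates rapidly with its two diastereomeric benzene oxide valence tautomers. The epoxy alcohol and the dibromide before it are carried as diastereomer mixtures at ring carbons whose configuration disappears on dehydrobromination.

**Ring B**

Step 1
Reactants: 1 tert-butyl(dimethyl)(prop-2-yn-1-yloxy)silane; 2 ethylene
Product: 3 tert-butyl(dimethyl)[(2-methylidenebut-3-en-1-yl)oxy]silane
Conditions: second-generation Grubbs catalyst (3 mol %), ethylene (1 atm), CH2Cl2, 25 °C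
Reagents that add atoms: none
Why: Ethylene–alkyne cross enyne metathesis turns a terminal propargylic ether into the 2-substituted buta-1,3-diene with full atom economy and without forming a stereocentre.

Step 2
Reactants: 3 silyloxymethyl butadiene; 4 methyl propiolate
Product: 5 methyl 4-({[tert-butyl(dimethyl)silyl]oxy}methyl)cyclohexa-1,4-diene-1-carboxylate
Conditions: toluene, BHT (cat.), 110 °C, sealed tube; chromatography to remove the 1,3-regioisomer
Reagents that add atoms: none
Why: The thermal Diels–Alder reaction of a 2-substituted butadiene with an alkynoate gives the skipped cyclohexa-1,4-diene, the 1,4-("para") isomer being favoured because the larger HOMO coefficient at C1 of the diene pairs with the β-carbon of the propiolate.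

Step 3
Reactants: 5 diene ester
Product: 6 4-({[tert-butyl(dimethyl)silyl]oxy}methyl)-N-methoxy-N-methylcyclohexa-1,4-diene-1-carboxamide
Conditions: MeNH(OMe)·HCl (1.6 equiv), iPrMgCl (3.2 equiv), THF, −20 °C
Reagents that add atoms: N,O-dimethylhydroxylamine hydrochloride, CNOC.Cl
Why: Weinreb amide formation by aminolysis of the ester with the chloromagnesium amide is fast at low temperature and leaves the silyl ether and the skipped diene untouched.

Step 4
Reactants: 6 Weinreb amide; 7 prop-1-yn-1-ylmagnesium bromide
Product: 8 1-[4-({[tert-butyl(dimethyl)silyl]oxy}methyl)cyclohexa-1,4-dien-1-yl]but-2-yn-1-one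
Conditions: THF, −20 → 0 °C; inverse quench into cold aq. NH4Cl
Reagents that add atoms: none
Why: In the Weinreb ketone synthesis the magnesium chelate of the tetrahedral intermediate survives until the cold quench, so the alkynyl Grignard reagent adds only once and gives the cross-conjugated enynone.

Step 5
Reactants: 8 enynone
Product: 9 (1R)-1-[4-({[tert-butyl(dimethyl)silyl]oxy}methyl)cyclohexa-1,4-dien-1-yl]but-2-yn-1-ol
Conditions: (R)-2-methyl-CBS-oxazaborolidine (0.3 equiv), catecholborane (1.5 equiv), toluene, −78 °C; then MeOH, aq. NaOH wash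
Reagents that add atoms: none
Why: Corey–Bakshi–Shibata reduction delivers hydride under catalyst control with the branched cyclohexadienyl group as the large and the propynyl group as the small substituent, which sets the carbinol centre (R by the CIP rules here, the same spatial arrangement as the (S)-carbinol of the target).

Step 6
Reactants: 9 dienyl carbinol
Product: 10 (1S)-1-[4-({[tert-butyl(dimethyl)silyl]oxy}methyl)-7-oxabicyclo[4.1.0]hept-3-en-1-yl]but-2-yn-1-ol
Conditions: VO(acac)2 (5 mol %), tBuOOH (1.2 equiv, in decane), CH2Cl2, 0 °C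
Reagents that add atoms: tert-butyl hydroperoxide, CC(C)(C)OO
Why: Hydroxyl-directed vanadium-catalysed epoxidation selects the allylic-alcohol olefin over the remote silyloxymethyl-substituted olefin and the alkyne, and the configuration of the new oxirane carbons is irrelevant because it is erased in step 8.

Step 7
Reactants: 10 epoxy alcohol
Product: 11 (1S)-1-[3,4-dibromo-4-({[tert-butyl(dimethyl)silyl]oxy}methyl)-7-oxabicyclo[4.1.0]heptan-1-yl]but-2-yn-1-ol
Conditions: Br2 (1.05 equiv), CH2Cl2, −78 °C, dark
Reagents that add atoms: bromine, BrBr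
Why: Anti addition of bromine to the only remaining electron-rich olefin (the alkyne reacts far more slowly at −78 °C) follows the classical bromination of cyclohexa-1,4-diene monoepoxides, and the bromine-bearing centres are removed again in step 8.

Step 8
Reactants: 11 dibromo epoxy alcohol
Product: 12 (1S)-1-[5-({[tert-butyl(dimethyl)silyl]oxy}methyl)oxepin-2-yl]but-2-yn-1-ol
Conditions: DBU (3.5 equiv), THF, 0 → 25 °C, dark; filtration through basic Al2O3, used at once
Reagents that add atoms: none
Why: Twofold E2 dehydrobromination of a 4,5-dibromo-1,2-epoxycyclohexane is the standard entry to benzene oxides, and the product rests largely as the oxepin valence tautomer, so the carbinol is the only stereocentre left.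

Step 9
Reactants: 12 oxepin carbinol
Product: 15 (1S)-1-[4-({[tert-butyl(dimethyl)silyl]oxy}methyl)-2,5-dihydroxy-7-oxabicyclo[4.1.0]hept-3-en-1-yl]but-2-yn-1-ol, via arene oxide 13 (not isolated), via endoperoxide 14 (not isolated)
Conditions: O2, tetraphenylporphyrin (1 mol %), visible light (λ > 500 nm), CH2Cl2, −40 °C; then thiourea (1.5 equiv), MeOH, −40 → 20 °C
Reagents that add atoms: dioxygen, O=O
Why: The oxepin ring (O1, C2–C7) is in fast thermal equilibrium with its benzene oxide tautomers through a disrotatory 6π electrocyclisation that forms the C2–C7 σ bond and so closes the three-membered oxirane and the six-membered carbocycle in one pericyclic event; the s-cis diene of arene oxide 13 is then captured by singlet oxygen in a [4+2] cycloaddition, and thiourea reduces the O–O bond of 14 with retention at both carbons. The closest known reaction type is the sensitised photooxygenation of benzene oxide–oxepin pairs that carry a substituent on an oxirane carbon, which gives endoperoxides anti to the oxirane, followed by thiourea reduction to epoxy cis-1,4-diols. The relative configuration of the four ring centres follows from the suprafacial delivery of the peroxide bridge to C2 and C5 (numbering of 15) on the face opposite the oxirane oxygen, so both hydroxyls are cis to each other and anti to the epoxide. The absolute sense is relayed from the (S)-carbinol under Curtin–Hammett conditions, since the two diastereomeric arene oxides interconvert through 12 much faster than they are oxygenated: in 13 the carbinol C–H can lie over the ring while the hydroxyl sits beside diene terminus C2 on the attacked face and hydrogen-bonds the incoming oxygen (the known hydroxyl-directing effect of chiral allylic alcohols on singlet oxygen), whereas in the other diastereomer that position is taken by the propynyl group. The step needs chemo- and periselectivity, which are secured because the alkyne is inert to singlet oxygen, the side-chain diene and ring A are attached only afterwards, the non-protic solvent keeps the directing hydrogen bond, and the low temperature prevents rearrangement of 14 to a bis-epoxide.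

Step 10
Reactants: 15 epoxy triol
Product: 16 (Z)-alkenylsilane: (1S,2Z)-3-[benzyl(dimethyl)silyl]-1-[ring B as in 15]but-2-en-1-ol
Conditions: BnMe2SiH (1.3 equiv), [Cp*Ru(MeCN)3]PF6 (5 mol %), acetone, 0 → 25 °C
Reagents that add atoms: benzyldimethylsilane, C[SiH](C)Cc1ccccc1
Why: Ruthenium-catalysed trans-hydrosilylation of an internal propargylic alcohol places silicon on the alkyne carbon distal to the hydroxyl and adds H and Si anti, which gives the (Z)-alkenylsilane with silicon cis to the carbinol carbon and leaves the oxirane, the ring olefin and the free hydroxyls untouched.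

**Ring A**

Step 11
Reactants: 17 geranyl acetate
Product: 18 (2E)-5-[(2R)-3,3-dimethyloxiran-2-yl]-3-methylpent-2-en-1-yl acetate
Conditions: D-fructose-derived Shi ketone (0.3 equiv), Oxone (2KHSO5·KHSO4·K2SO4), K2CO3, Bu4NHSO4, MeCN–dimethoxymethane–aq. buffer (pH 10.5), 0 °C
Reagents that add atoms: potassium peroxymonosulfate (active component of Oxone), [K+].[O-]S(=O)(=O)OO
Why: Shi epoxidation through a chiral dioxirane and a spiro transition state oxidises the electron-rich 6,7-olefin in preference to the acetate-deactivated allylic olefin and sets the (R)-centre under catalyst control.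

Step 12
Reactants: 18 (R)-6,7-epoxygeranyl acetate
Product: 19 [(1S,5R)-5-hydroxy-2,6,6-trimethylcyclohex-2-en-1-yl]methyl acetate
Conditions: ZrCl4 (1.1 equiv), CH2Cl2, 0 → 25 °C; AgNO3-impregnated silica to remove the exocyclic olefin isomer
Reagents that add atoms: none
Why: The Lewis acid-promoted cation–olefin cyclisation of the epoxide through a chair transition state opens the tertiary oxirane carbon with inversion, keeps the C–O bond of the (R)-centre and places hydroxyl and acetoxymethyl both equatorial (cis-1,3), and proton loss from the ring methylene gives the endocyclic trisubstituted olefin.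

Step 13
Reactants: 19 hydroxy acetate
Product: 20 [(1S,5R)-2,6,6-trimethyl-5-(triethylsilyloxy)cyclohex-2-en-1-yl]methyl acetate
Conditions: Et3SiCl (1.3 equiv), imidazole, DMF, 0 °C
Reagents that add atoms: chlorotriethylsilane, CC[Si](Cl)(CC)CC
Why: Silylation of the secondary alcohol prevents its oxidation in step 15 and the lactol formation that the cis-1,3 hydroxy aldehyde would otherwise undergo.

Step 14
Reactants: 20 silyl ether acetate
Product: 21 [(1S,5R)-2,6,6-trimethyl-5-(triethylsilyloxy)cyclohex-2-en-1-yl]methanol
Conditions: K2CO3 (0.3 equiv), MeOH, 0 → 20 °C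
Reagents that add atoms: none
Why: Base-catalysed transesterification removes the primary acetate while the hindered secondary triethylsilyl ether survives.

Step 15
Reactants: 21 primary alcohol
Product: 22 (1S,5R)-2,6,6-trimethyl-5-(triethylsilyloxy)cyclohex-2-ene-1-carbaldehyde
Conditions: Dess–Martin periodinane (1.3 equiv), NaHCO3, CH2Cl2, 0 °C; used directly
Reagents that add atoms: none
Why: Dess–Martin oxidation under buffered, non-basic conditions gives the β,γ-unsaturated aldehyde without epimerisation of the α-centre or migration of the olefin into conjugation.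

Step 16
Reactants: 22 aldehyde
Product: 23 triethyl({(1R,5S)-5-[(E)-2-iodoethenyl]-4,6,6-trimethylcyclohex-3-en-1-yl}oxy)silane
Conditions: CrCl2 (6 equiv), CHI3 (2 equiv), THF–dioxane, 0 → 20 °C
Reagents that add atoms: iodoform, IC(I)I
Why: Takai olefination with the geminal dichromium reagent is non-basic, so the α-stereocentre is kept, and it gives the (E)-alkenyl iodide selectively with α-branched aldehydes.

**Union**

Step 17
Reactants: 16 ring-B (Z)-alkenylsilane; 23 ring-A (E)-alkenyl iodide
Product: 25 target CNP0389279.1, via coupled bis-silyl ether 24 (not isolated)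
Conditions: Pd2(dba)3·CHCl3 (5 mol %), TBAF (1 M in THF, 6 equiv), THF, 0 → 25 °C
Reagents that add atoms: none
Why: In the Hiyama–Denmark coupling fluoride cleaves the benzyl group from silicon, the resulting silanolate (assisted by the neighbouring carbinol) transmetalates to palladium, and both olefin geometries are retained, so the (2Z,4E)-diene forms, while the excess fluoride removes both silyl ethers in the same flask.

**Compound list**
1 | tert-butyl(dimethyl)(prop-2-yn-1-yloxy)silane | C#CCO[Si](C)(C)C(C)(C)C | starting material
2 | ethylene | C=C | starting material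
3 | tert-butyl(dimethyl)[(2-methylidenebut-3-en-1-yl)oxy]silane | C=CC(=C)CO[Si](C)(C)C(C)(C)C | intermediate
4 | methyl propiolate | C#CC(=O)OC | starting material
5 | methyl 4-({[tert-butyl(dimethyl)silyl]oxy}methyl)cyclohexa-1,4-diene-1-carboxylate | COC(=O)C1=CCC(CO[Si](C)(C)C(C)(C)C)=CC1 | intermediate
6 | 4-({[tert-butyl(dimethyl)silyl]oxy}methyl)-N-methoxy-N-methylcyclohexa-1,4-diene-1-carboxamide | CON(C)C(=O)C1=CCC(CO[Si](C)(C)C(C)(C)C)=CC1 | intermediate
7 | prop-1-yn-1-ylmagnesium bromide | CC#C[Mg]Br | starting material
8 | 1-[4-({[tert-butyl(dimethyl)silyl]oxy}methyl)cyclohexa-1,4-dien-1-yl]but-2-yn-1-one | CC#CC(=O)C1=CCC(CO[Si](C)(C)C(C)(C)C)=CC1 | intermediate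
9 | (1R)-1-[4-({[tert-butyl(dimethyl)silyl]oxy}methyl)cyclohexa-1,4-dien-1-yl]but-2-yn-1-ol | CC#C[C@H](O)C1=CCC(CO[Si](C)(C)C(C)(C)C)=CC1 | intermediate
10 | (1S)-1-[4-({[tert-butyl(dimethyl)silyl]oxy}methyl)-7-oxabicyclo[4.1.0]hept-3-en-1-yl]but-2-yn-1-ol, oxirane carbons not assigned (diastereomers carried together) | CC#C[C@H](O)C12OC1CC(CO[Si](C)(C)C(C)(C)C)=CC2 | intermediate
11 | (1S)-1-[3,4-dibromo-4-({[tert-butyl(dimethyl)silyl]oxy}methyl)-7-oxabicyclo[4.1.0]heptan-1-yl]but-2-yn-1-ol, trans-dibromide, ring centres not assigned | CC#C[C@H](O)C12OC1CC(Br)(CO[Si](C)(C)C(C)(C)C)C(Br)C2 | intermediate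
12 | (1S)-1-[5-({[tert-butyl(dimethyl)silyl]oxy}methyl)oxepin-2-yl]but-2-yn-1-ol | CC#C[C@H](O)C1=CC=C(CO[Si](C)(C)C(C)(C)C)C=CO1 | intermediate
13 | (1S)-1-[4-({[tert-butyl(dimethyl)silyl]oxy}methyl)-7-oxabicyclo[4.1.0]hepta-2,4-dien-1-yl]but-2-yn-1-ol, the arene oxide diastereomer with the oxirane configuration of the target | CC#C[C@H](O)[C@]12O[C@H]1C=C(CO[Si](C)(C)C(C)(C)C)C=C2 | intermediate (not isolated)
14 | endoperoxide of 13: O–O bridge from C2 to C5, anti to the oxirane oxygen, (S)-carbinol | CC#C[C@H](O)[C@]12O[C@H]1[C@H](O3)C(CO[Si](C)(C)C(C)(C)C)=C[C@@H]2O3 | intermediate (not isolated)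
15 | (1S)-1-[4-({[tert-butyl(dimethyl)silyl]oxy}methyl)-2,5-dihydroxy-7-oxabicyclo[4.1.0]hept-3-en-1-yl]but-2-yn-1-ol; ring hydroxyls (2S,5R) cis to each other and to the C1 side chain, anti to the oxirane (C6 S) | CC#C[C@H](O)[C@]12O[C@H]1[C@H](O)C(CO[Si](C)(C)C(C)(C)C)=C[C@@H]2O | intermediate
16 | (1S,2Z)-3-[benzyl(dimethyl)silyl]-1-[ring B as in 15]but-2-en-1-ol; silicon cis to the carbinol carbon | C[Si](C)(Cc1ccccc1)/C(C)=C\[C@H](O)[C@]12O[C@H]1[C@H](O)C(CO[Si](C)(C)C(C)(C)C)=C[C@@H]2O | intermediate
17 | geranyl acetate | CC(C)=CCC/C(C)=C/COC(C)=O | starting material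
18 | (2E)-5-[(2R)-3,3-dimethyloxiran-2-yl]-3-methylpent-2-en-1-yl acetate | CC1(C)O[C@@H]1CC/C(C)=C/COC(C)=O | intermediate
19 | [(1S,5R)-5-hydroxy-2,6,6-trimethylcyclohex-2-en-1-yl]methyl acetate (hydroxyl and acetoxymethyl cis) | CC1=CC[C@@H](O)C(C)(C)[C@H]1COC(C)=O | intermediate
20 | [(1S,5R)-2,6,6-trimethyl-5-(triethylsilyloxy)cyclohex-2-en-1-yl]methyl acetate | CC1=CC[C@@H](O[Si](CC)(CC)CC)C(C)(C)[C@H]1COC(C)=O | intermediate
21 | [(1S,5R)-2,6,6-trimethyl-5-(triethylsilyloxy)cyclohex-2-en-1-yl]methanol | CC1=CC[C@@H](O[Si](CC)(CC)CC)C(C)(C)[C@H]1CO | intermediate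
22 | (1S,5R)-2,6,6-trimethyl-5-(triethylsilyloxy)cyclohex-2-ene-1-carbaldehyde | CC1=CC[C@@H](O[Si](CC)(CC)CC)C(C)(C)[C@H]1C=O | intermediate
23 | triethyl({(1R,5S)-5-[(E)-2-iodoethenyl]-4,6,6-trimethylcyclohex-3-en-1-yl}oxy)silane | CC1=CC[C@@H](O[Si](CC)(CC)CC)C(C)(C)[C@H]1/C=C/I | intermediate
24 | coupled (2Z,4E)-diene still carrying the tert-butyldimethylsilyl ether on the ring-B CH2O and the triethylsilyl ether on ring A | CC1=CC[C@@H](O[Si](CC)(CC)CC)C(C)(C)[C@H]1/C=C/C(C)=C\[C@H](O)[C@]12O[C@H]1[C@H](O)C(CO[Si](C)(C)C(C)(C)C)=C[C@@H]2O | intermediate (not isolated)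
25 | CNP0389279.1: (S)-dienyl carbinol joining ring A [(1S,5R)-5-hydroxy-2,6,6-trimethylcyclohex-2-en-1-yl] through the (2Z,4E)-diene to ring B [4-(hydroxymethyl)-7-oxabicyclo[4.1.0]hept-3-ene-2,5-diol, hydroxyls cis to each other and to the side chain, anti to the oxirane] | CC1=CC[C@@H](O)C(C)(C)[C@H]1/C=C/C(C)=C\[C@H](O)[C@]12O[C@H]1[C@H](O)C(CO)=C[C@@H]2O | target

**Step count and risks**
Total steps: 17. Longest linear sequence: 11 (steps 1–10 and 17).

Steps most likely to fail:

1. Step 9. The carbinol may steer singlet oxygen to the other face of the equilibrating arene oxides (mismatched relay). If the selection is merely weak, the two diastereomeric triols are separable and each is a single enantiomer. If it runs in the wrong sense, the fallback sets out from 8 and comes back to the route at 14.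
 - Reduction of 8 with the (S)-configured CBS catalyst gives the enantiomeric dienyl carbinol F1.
 - Directed epoxidation, bromination and dehydrobromination exactly as in steps 6–8 give epoxy alcohol F2, dibromide F3 and the (R)-oxepin carbinol F4.
 - Photooxygenation as in step 9, but without thiourea, passes through arene oxide F5 to the carbinol-epimeric endoperoxide F6. By mirror-image logic F6 now has the ring configuration of the target; it is isolated at or below 0 °C.
 - Its single free hydroxyl is oxidised with Dess–Martin periodinane to the epoxy ynone endoperoxide F7.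
 - Chelation-controlled 1,2-reduction (Zn(BH4)2, Et2O, −30 °C) gives 14. Zinc bridges the carbonyl and oxirane oxygens and hydride enters anti to the oxirane C–C bond; this is the known anti-selective reduction of α,β-epoxy ketones, and borohydride leaves the dialkyl peroxide intact.
 - Thiourea converts 14 into 15 as in step 9.

2. Step 17. Hydroxyl-assisted protodesilylation of the alkenylsilane, or fluoride-induced oxirane migration, may outrun transmetalation. The fallback is a fluoride-free boron-based union; it sets out from 16 and 22 and comes back at 24.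
 - Iododesilylation of 16 with N-iodosuccinimide in hexafluoroisopropanol at 0 °C (ipso substitution with retention) gives the (Z)-alkenyl iodide F8.
 - Aldehyde 22 is homologated by the boron variant of the Takai olefination (CrCl2, LiI, Cl2CHB(pin), THF) to the (E)-alkenylboronate F9.
 - Suzuki–Miyaura coupling of F8 and F9 (Pd(PPh3)4, aq. K3PO4, THF, 40 °C) gives 24, now isolated.
 - Both silyl ethers are removed with TBAF buffered with AcOH to give 25.

3. Step 2. The 1,4-/1,3-regioselectivity of the cycloaddition may be insufficient, with co-elution of the isomers. The fallback sets out from 3 and comes back at 5.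
 - Cobalt-catalysed formal [4+2] cycloaddition of 3 with 2-ethynyl-4,4,5,5-tetramethyl-1,3,2-dioxaborolane (CoBr2(dppe) 5 mol %, Zn, ZnI2, CH2Cl2, 25 °C) gives the dienylboronate F10. This metallacycle-mediated reaction type gives 1,4-disubstituted cyclohexa-1,4-dienes from 2-substituted dienes and terminal alkynes.
 - Ipso-iododeboronation (N-iodosuccinimide, MeCN, 0 °C, dark) gives the dienyl iodide F11.
 - Iodine–lithium exchange (tBuLi, Et2O, −78 °C) and trapping with methyl chloroformate return ester 5.

**Further compounds**
F1 | step 9 | (1S)-1-[4-({[tert-butyl(dimethyl)silyl]oxy}methyl)cyclohexa-1,4-dien-1-yl]but-2-yn-1-ol (enantiomer of 9) | CC#C[C@@H](O)C1=CCC(CO[Si](C)(C)C(C)(C)C)=CC1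
F2 | step 9 | (1R)-1-[4-({[tert-butyl(dimethyl)silyl]oxy}methyl)-7-oxabicyclo[4.1.0]hept-3-en-1-yl]but-2-yn-1-ol | CC#C[C@@H](O)C12OC1CC(CO[Si](C)(C)C(C)(C)C)=CC2
F3 | step 9 | (1R)-1-[3,4-dibromo-4-({[tert-butyl(dimethyl)silyl]oxy}methyl)-7-oxabicyclo[4.1.0]heptan-1-yl]but-2-yn-1-ol | CC#C[C@@H](O)C12OC1CC(Br)(CO[Si](C)(C)C(C)(C)C)C(Br)C2
F4 | step 9 | (1R)-1-[5-({[tert-butyl(dimethyl)silyl]oxy}methyl)oxepin-2-yl]but-2-yn-1-ol | CC#C[C@@H](O)C1=CC=C(CO[Si](C)(C)C(C)(C)C)C=CO1
F5 | step 9 | arene oxide with the oxirane configuration of the target and the (R)-carbinol | CC#C[C@@H](O)[C@]12O[C@H]1C=C(CO[Si](C)(C)C(C)(C)C)C=C2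
F6 | step 9 | carbinol epimer of endoperoxide 14 | CC#C[C@@H](O)[C@]12O[C@H]1[C@H](O3)C(CO[Si](C)(C)C(C)(C)C)=C[C@@H]2O3
F7 | step 9 | epoxy ynone endoperoxide (ketone in place of the carbinol of 14) | CC#CC(=O)[C@]12O[C@H]1[C@H](O3)C(CO[Si](C)(C)C(C)(C)C)=C[C@@H]2O3
F8 | step 17 | (1S,2Z)-3-iodo-1-[ring B as in 15]but-2-en-1-ol | I/C(C)=C\[C@H](O)[C@]12O[C@H]1[C@H](O)C(CO[Si](C)(C)C(C)(C)C)=C[C@@H]2O
F9 | step 17 | ring-A (E)-alkenyl pinacol boronate, triethylsilyl ether | CC1=CC[C@@H](O[Si](CC)(CC)CC)C(C)(C)[C@H]1/C=C/B1OC(C)(C)C(C)(C)O1
F10 | step 2 | 2-[4-({[tert-butyl(dimethyl)silyl]oxy}methyl)cyclohexa-1,4-dien-1-yl]-4,4,5,5-tetramethyl-1,3,2-dioxaborolane | CC1(C)OB(OC1(C)C)C1=CCC(CO[Si](C)(C)C(C)(C)C)=CC1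
F11 | step 2 | tert-butyl[(4-iodocyclohexa-1,4-dien-1-yl)methoxy]dimethylsilane | IC1=CCC(CO[Si](C)(C)C(C)(C)C)=CC1
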